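## Retrosynthetic overview

- The target is cut at the secondary alkyl C–O(aryl) bond (SN2 with inversion). This gives (S)-3-(3,4,5-trimethoxyphenyl)propane-1,2-diol and 4-allyl-2,6-dimethoxyphenol, the phenol being used as its trimethylsilyl ether.
- The diol stays unprotected. It is activated as a P(V) dioxaphospholane, and the aryl silyl ether caps the primary oxygen and hands its aryloxide to the secondary carbon (new silyl-relay Mitsunobu etherification).
- The diol is cut at the aryl–CH2 bond to give 3,4,5-trimethoxyphenyl Grignard and (R)-glycidol, which supplies the only stereocentre.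
- No ring is built. Both benzene rings are bought intact, the epoxide is opened in step 1, and the dioxaphospholane ring in step 3 is transient.

Assumption: the SMILES is read as (R) at the ether-bearing carbon (OAr > CH2OH > CH2Ar > H), and commercial (R)-glycidol of at least 98% ee is used.

## Route

**Step 1**
Reactants: 1 5-bromo-1,2,3-trimethoxybenzene; 2 (R)-glycidol [(2R)-oxiran-2-ylmethanol]
Product: 4 (2S)-3-(3,4,5-trimethoxyphenyl)propane-1,2-diol, via 3,4,5-trimethoxyphenylmagnesium bromide 3 (not isolated)
Conditions: 1 (2.5 equiv), Mg, THF, 50 °C; CuI (10 mol %), −30 °C; 2 (1.0 equiv), −30 → 0 °C, 2 h; 1 M HCl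
Reagents that add atoms: none
Why: Copper-catalysed Grignard opening of a terminal epoxide, in which the first equivalent of 3 only deprotonates the OH and the second attacks the unsubstituted epoxide carbon, so the C2–O bond is untouched and the glycidol stereocentre carries over (R becomes S only through CIP ranking), while the Payne rearrangement of the glycidol alkoxide is degenerate and returns the same enantiomer.

**Step 2**
Reactants: 5 4-allyl-2,6-dimethoxyphenol
Product: 6 (4-allyl-2,6-dimethoxyphenoxy)trimethylsilane
Conditions: HMDS (0.7 equiv), saccharin (1 mol %), neat, 80 °C, 2 h; bulb-to-bulb distillation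
Reagents that add atoms: hexamethyldisilazane (HMDS), C[Si](C)(C)N[Si](C)(C)C
Why: Acid-catalysed O-silylation of a phenol with HMDS is driven by loss of NH3, leaves the allyl and methoxy groups untouched, and creates no stereocentre.

**Step 3**
Reactants: 4 (2S)-3-(3,4,5-trimethoxyphenyl)propane-1,2-diol; 6 (4-allyl-2,6-dimethoxyphenoxy)trimethylsilane
Product: 10 (2R)-2-(4-allyl-2,6-dimethoxyphenoxy)-3-(3,4,5-trimethoxyphenyl)propan-1-ol, via triphenyl-dioxaphospholane 7 (not isolated), via secondary oxyphosphonium aryloxide ion pair 8 (not isolated), via primary trimethylsilyl ether 9 (not isolated)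
Conditions: 4, PPh3 (1.15 equiv), DIAD (1.1 equiv), toluene, 0 °C, 30 min; then 6 (1.3 equiv), 0 → 40 °C, 12 h; then MeOH, citric acid (10 mol %), rt, 30 min
Reagents that add atoms: none
Why: Proposed new method: a silyl-relay Mitsunobu etherification of an unprotected terminal 1,2-diol, in which PPh3/DIAD first ties both hydroxyls of 4 into the σ5-dioxaphospholane 7 (DIAD is spent before the allyl arene enters); the less hindered primary oxygen of 7 (apical P–O bond, or the primary alkoxide of its ring-opened betaine) then attacks silicon of 6 and expels the far better leaving aryloxide (pKa about 10 against 16), so one event caps the primary oxygen, leaves Ph3P+ on the secondary oxygen and frees exactly one aryloxide beside it (ion pair 8); 8 collapses by SN2 with loss of Ph3P=O, forming the C–O bond with inversion (S to R) to give 9, whose labile primary TMS ether is methanolysed in the same flask; the closest known reaction types are the Mitsunobu substitution of terminal 1,2-diols with Me3SiN3, which gives 2-azido-1-silyloxy products with inversion through the same phosphoranes, and the ordinary Mitsunobu aryl ether synthesis with 2,6-dimethoxyphenols, whereas an aryl silyl ether acting as both silyl donor and O-nucleophile has not been shown.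

## Compound list

1 | 5-bromo-1,2,3-trimethoxybenzene | COc1cc(Br)cc(OC)c1OC | starting material
2 | (R)-glycidol, (2R)-oxiran-2-ylmethanol | OC[C@@H]1CO1 | starting material
3 | 3,4,5-trimethoxyphenylmagnesium bromide | COc1cc([Mg]Br)cc(OC)c1OC | intermediate
4 | (2S)-3-(3,4,5-trimethoxyphenyl)propane-1,2-diol | OC[C@@H](O)Cc1cc(OC)c(OC)c(OC)c1 | intermediate
5 | 4-allyl-2,6-dimethoxyphenol | C=CCc1cc(OC)c(O)c(OC)c1 | starting material
6 | (4-allyl-2,6-dimethoxyphenoxy)trimethylsilane | C=CCc1cc(OC)c(O[Si](C)(C)C)c(OC)c1 | intermediate
7 | (4S)-2,2,2-triphenyl-4-(3,4,5-trimethoxybenzyl)-1,3,2λ5-dioxaphospholane | O1C[C@H](Cc2cc(OC)c(OC)c(OC)c2)OP1(c2ccccc2)(c2ccccc2)c2ccccc2 | intermediate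
8 | {[(2S)-1-(trimethylsilyloxy)-3-(3,4,5-trimethoxyphenyl)propan-2-yl]oxy}triphenylphosphonium 4-allyl-2,6-dimethoxyphenoxide | C[Si](C)(C)OC[C@@H](O[P+](c1ccccc1)(c1ccccc1)c1ccccc1)Cc1cc(OC)c(OC)c(OC)c1.[O-]c1c(OC)cc(CC=C)cc1OC | intermediate
9 | {[(2R)-2-(4-allyl-2,6-dimethoxyphenoxy)-3-(3,4,5-trimethoxyphenyl)propyl]oxy}trimethylsilane | C[Si](C)(C)OC[C@H](Oc1c(OC)cc(CC=C)cc1OC)Cc1cc(OC)c(OC)c(OC)c1 | intermediate
10 | (2R)-2-(4-allyl-2,6-dimethoxyphenoxy)-3-(3,4,5-trimethoxyphenyl)propan-1-ol (CNP0175911.1) | C=CCc1cc(OC)c(O[C@@H](CO)Cc2cc(OC)c(OC)c(OC)c2)c(OC)c1 | target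

## Step count and risks

Total step count: 3. Longest linear sequence: 2 (1 + 2 → 4 → 10, or 5 → 6 → 10).

**Most likely to fail, first: step 3 (the new step).**
- Silyl transfer from 6 may be slower than thermal collapse of 7 to the epoxide.
- If silyl transfer is reversible, material may leak through the primary oxyphosphonium isomer to the 1-O-aryl regioisomer.
- E2 elimination to the cinnamyl silyl ether, or aryl participation that erodes ee, would show up on chiral HPLC.

The fallback uses known chemistry, sets out from 4 and returns at 10. The primary hydroxyl is silylated selectively (TBSCl 1.05 equiv, imidazole, CH2Cl2, 0 °C) to give (2S)-1-(tert-butyldimethylsilyloxy)-3-(3,4,5-trimethoxyphenyl)propan-2-ol F1. Ordinary Mitsunobu etherification with free phenol 5 (PPh3, DIAD, toluene, 0 °C to rt, inversion) gives tert-butyl{[(2R)-2-(4-allyl-2,6-dimethoxyphenoxy)-3-(3,4,5-trimethoxyphenyl)propyl]oxy}dimethylsilane F2. TBAF in THF then releases 10. Step 2 is no longer needed, so the route becomes four linear steps.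

**Second: step 1.**
- The glycidol alkoxide can oligomerise.
- MgBr2 can open the epoxide to a bromohydrin.
- One equivalent of 3 is lost to the free OH.

The fallback sets out from 3 and returns at 4, using an electrophile without an OH and unveiling the hydroxyl later. Grignard 3 (1.2 equiv) with CuI (10 mol %) opens (S)-epichlorohydrin (ClC[C@@H]1CO1) in THF at −30 °C to give (2S)-1-chloro-3-(3,4,5-trimethoxyphenyl)propan-2-ol F3. Aqueous KOH in dioxane closes this at rt to (2S)-2-(3,4,5-trimethoxybenzyl)oxirane F4. On heating the dilute mixture to 90 °C, hydroxide opens F4 at its terminal carbon to give 4. The C2–O bond is never broken, so the configuration is kept.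

**Third: step 2.**
- The hindered phenol may silylate incompletely.
- Compound 6 may hydrolyse during isolation or storage.

The fallback sets out from 5 and returns at 6, now as an unisolated species. The separate step and the isolation are dropped. Phenol 5 is silylated in a second vessel with N,O-bis(trimethylsilyl)acetamide (0.5 equiv, toluene, 40 °C, 1 h), and this solution is transferred directly to preformed 7. The amide by-product is too weakly acidic to enter the Mitsunobu manifold. Any silyl group that ends up on the primary OH of 4 still leads to 9 by normal Mitsunobu reaction with free 5. This fallback makes no compound that the list lacks (none F0).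

## Further compounds

F1 | step 3 | (2S)-1-(tert-butyldimethylsilyloxy)-3-(3,4,5-trimethoxyphenyl)propan-2-ol | CC(C)(C)[Si](C)(C)OC[C@@H](O)Cc1cc(OC)c(OC)c(OC)c1
F2 | step 3 | tert-butyl{[(2R)-2-(4-allyl-2,6-dimethoxyphenoxy)-3-(3,4,5-trimethoxyphenyl)propyl]oxy}dimethylsilane | CC(C)(C)[Si](C)(C)OC[C@H](Oc1c(OC)cc(CC=C)cc1OC)Cc1cc(OC)c(OC)c(OC)c1
F3 | step 1 | (2S)-1-chloro-3-(3,4,5-trimethoxyphenyl)propan-2-ol | ClC[C@@H](O)Cc1cc(OC)c(OC)c(OC)c1
F4 | step 1 | (2S)-2-(3,4,5-trimethoxybenzyl)oxirane | C1O[C@H]1Cc2cc(OC)c(OC)c(OC)c2
F0 | step 2 | none | none
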